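## Retrosynthetic overview

1. Target 25 ⇐ 24 ⇐ 23: the C15=C17 methylene is unmasked last by E1cB loss of pivalate from a β‑pivaloyloxymethyl group, after selective acetylation of O3.
2. 23 ⇐ 21: the 14‑membered carbocycle is closed last at C3–C4 by a Ni(0)/chiral‑NHC reductive ynal macrocyclisation (proposed new method; sets 3R and the 4E alkene).
3. 21 ⇐ 19: the ε‑lactone comes from Baeyer–Villiger ring expansion of a cyclohexanone; the quaternary C12 migrates with retention and becomes the tertiary C12–O centre.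
4. 19 ⇐ 14 + 8: C11–C12 by aldol then oxidation, C‑methylation of the β‑diketone (12S), CBS reduction (11R). 14 ⇐ cyclohexenone + C2 Grignard + CH2O by asymmetric conjugate addition with aldol trapping (1S, C17).
5. 8 ⇐ 1 + propyne + 1‑bromobut‑2‑yne (carbocupration sets 7Z). Ring order: six‑membered carbocycle (bought) → oxepanone (step 8) → 14‑membered ring (step 10).

Assumption: locants C1–C17 are those of the 13‑oxabicyclo[10.3.2]heptadecane name of the target (C18–C20 are the methyls on C4, C8, C12); for each chiral catalyst the antipode that gives the drawn centre is used.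

## Route

Step 1
Reactants: 1 2-(2-bromoethyl)-1,3-dioxolane; 2 propyne; 3 1-bromobut-2-yne
Product: 7 2-[(3Z)-3-methyloct-3-en-6-yn-1-yl]-1,3-dioxolane, via Grignard reagent 4 (not isolated), via alkylcopper 5 (not isolated), via Z-alkenylcopper 6 (not isolated)
Conditions: Mg, THF, 25 °C; CuBr·SMe2 (1.0 equiv), Et2O/Me2S, −45 °C; 2, −25 °C; 3, DMPU, −40 → 0 °C
Reagents that add atoms: none
Why: Normant syn‑carbocupration of propyne puts the alkyl chain and copper cis, which fixes the 7Z trisubstituted alkene, and the alkenylcopper is then alkylated with retention at the primary propargylic bromide (SN2 coupling).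

Step 2
Reactants: 7 2-[(3Z)-3-methyloct-3-en-6-yn-1-yl]-1,3-dioxolane
Product: 8 (4Z)-4-methylnon-4-en-7-ynal
Conditions: 1 M HCl, THF, 25 °C
Reagents that add atoms: water, SMILES O
Why: Acid‑catalysed acetal hydrolysis frees the C11 aldehyde; the skipped enyne is inert to dilute acid at room temperature.

Step 3
Reactants: 9 cyclohex-2-en-1-one; 10 2-(bromomethyl)-1,3-dioxolane
Product: 14 (2R,3S)-3-(1,3-dioxolan-2-ylmethyl)-2-[(pivaloyloxy)methyl]cyclohexan-1-one, via Grignard reagent 11 (not isolated), via magnesium enolate 12 (not isolated), via magnesium alkoxide 13 (not isolated)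
Conditions: 10, Mg, 2‑MeTHF, 30 °C; add to 9, CuBr·SMe2 (5 mol%), JosiPhos (6 mol%, the enantiomer that gives the 3S enolate 12), t‑BuOMe, −75 °C; CH2O (THF solution), −78 °C; PivCl, −78 → −20 °C
Reagents that add atoms: formaldehyde, SMILES C=O; pivaloyl chloride, SMILES CC(C)(C)C(Cl)=O
Why: Cu/ferrocenyl‑diphosphine‑catalysed asymmetric conjugate addition of the Grignard reagent sets C1 (3S); the regiodefined enolate is trapped by formaldehyde anti to the new substituent (tandem conjugate addition–aldol, 2,3‑trans, installs C17), and in‑situ acylation blocks C15 and stores C17 as a β‑acyloxy leaving group.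

Step 4
Reactants: 14 (2R,3S)-3-(1,3-dioxolan-2-ylmethyl)-2-[(pivaloyloxy)methyl]cyclohexan-1-one; 8 (4Z)-4-methylnon-4-en-7-ynal
Product: 16 (2R,3S)-3-(1,3-dioxolan-2-ylmethyl)-6-[(4Z)-1-hydroxy-4-methylnon-4-en-7-yn-1-yl]-2-[(pivaloyloxy)methyl]cyclohexan-1-one (mixture of C6/C1′ epimers), via lithium enolate 15 (not isolated)
Conditions: LDA (1.05 equiv), THF, −78 °C; 8, −78 °C; AcOH quench
Reagents that add atoms: none
Why: Kinetic deprotonation occurs only at the unhindered C12 methylene (C15 is a blocked methine) and the lithium enolate undergoes a directed aldol addition; the two new centres are left unassigned because they are erased or reset in steps 5–7.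

Step 5
Reactants: 16 aldol adduct (epimer mixture)
Product: 17 (2R,3S)-3-(1,3-dioxolan-2-ylmethyl)-6-[(4Z)-4-methylnon-4-en-7-ynoyl]-2-[(pivaloyloxy)methyl]cyclohexan-1-one (keto/enol mixture)
Conditions: Dess–Martin periodinane, CH2Cl2, 0 → 25 °C
Reagents that add atoms: none
Why: Dess–Martin oxidation of the β‑hydroxy ketone gives the 2‑acylcyclohexanone and converges all aldol epimers without touching ester, acetal, alkene or alkyne.

Step 6
Reactants: 17 2-acylcyclohexanone
Product: 18 (2S,5S,6R)-5-(1,3-dioxolan-2-ylmethyl)-2-methyl-2-[(4Z)-4-methylnon-4-en-7-ynoyl]-6-[(pivaloyloxy)methyl]cyclohexan-1-one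
Conditions: K2CO3, MeI, acetone, 25 °C
Reagents that add atoms: iodomethane, SMILES CI
Why: C‑alkylation of the β‑diketonate (only C12–H is acidic enough for carbonate) creates the quaternary centre; MeI attacks axially on the face anti to the C15 substituent and syn to the equatorial C1 substituent, so the methyl ends cis to C2 (12S).

Step 7
Reactants: 18 2-acyl-2-methylcyclohexanone
Product: 19 (2S,5S,6R)-5-(1,3-dioxolan-2-ylmethyl)-2-[(1R,4Z)-1-hydroxy-4-methylnon-4-en-7-yn-1-yl]-2-methyl-6-[(pivaloyloxy)methyl]cyclohexan-1-one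
Conditions: (S)‑Me‑CBS oxazaborolidine (0.5 equiv), catecholborane (2 equiv), toluene, −45 °C; MeOH, pH 7 buffer
Reagents that add atoms: none
Why: Corey–Bakshi–Shibata reduction: the side‑chain ketone (quaternary carbon vs CH2) is far more accessible than the 2,2,6‑trisubstituted ring ketone, and the (S)‑catalyst with RL = quaternary carbon gives the 11R alcohol under catalyst control; catecholborane does not hydroborate the alkene or alkyne at this temperature.

Step 8
Reactants: 19 β-hydroxy cyclohexanone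
Product: 20 [(3R,4S,7S)-4-(1,3-dioxolan-2-ylmethyl)-7-[(1R,4Z)-1-hydroxy-4-methylnon-4-en-7-yn-1-yl]-7-methyl-2-oxooxepan-3-yl]methyl 2,2-dimethylpropanoate
Conditions: Me3SiOOSiMe3 (3 equiv), SnCl4 (15 mol%), trans‑cyclohexane‑1,2‑diamine (15 mol%), 4 Å MS, CH2Cl2, 0 → 25 °C; citric acid work‑up
Reagents that add atoms: bis(trimethylsilyl) peroxide, SMILES C[Si](C)(C)OO[Si](C)(C)C
Why: Baeyer–Villiger ring expansion (6 → 7): the Sn(IV)‑activated ketone adds the nucleophilic silyl peroxide and the fully substituted C12 migrates to oxygen with retention (C15, carrying the β‑acyloxy group, migrates poorly), giving the ε‑lactone and the tertiary C12–O centre, while this non‑electrophilic oxidant leaves the isolated C=C and C≡C bonds alone.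

Step 9
Reactants: 20 lactone acetal
Product: 21 [(3R,4S,7S)-7-[(1R,4Z)-1-hydroxy-4-methylnon-4-en-7-yn-1-yl]-7-methyl-2-oxo-4-(2-oxoethyl)oxepan-3-yl]methyl 2,2-dimethylpropanoate
Conditions: TsOH·H2O (0.2 equiv), THF/H2O 4:1, 45 °C
Reagents that add atoms: water, SMILES O
Why: Acetal hydrolysis releases the C3 aldehyde; lactone, pivalate and the secondary alcohol are stable to catalytic acid.

Step 10
Reactants: 21 seco ynal
Product: 23 [(1S,3R,4E,7Z,11R,12S,15R)-3,11-dihydroxy-4,8,12-trimethyl-14-oxo-13-oxabicyclo[10.3.2]heptadeca-4,7-dien-15-yl]methyl 2,2-dimethylpropanoate, via triethylsilyl ether 22 (not isolated)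
Conditions: Ni(cod)2 (20 mol%), (4S,5S)‑1,3‑dimesityl‑4,5‑diphenylimidazolin‑2‑ylidene (22 mol%), Et3SiH (4 equiv), THF, 40 °C, syringe‑pump addition to 2 mM; then AcOH/THF/H2O, 25 °C
Reagents that add atoms: none
Why: Proposed new method: Ni(0)–NHC oxidative cyclisation of the aldehyde and the methyl alkyne gives an oxanickelacyclopentene with the C–C bond at the methyl‑bearing C4 (endo mode, favoured by small N‑aryl groups), and Si–H σ‑bond metathesis with C–H reductive elimination delivers H syn, which gives the 4E alkene and the 14‑membered ring; the C2‑symmetric backbone of the carbene is proposed to select the aldehyde face in the ring‑forming step and so set 3R by catalyst control. The closest known reactions are the achiral Ni–NHC/silane reductive macrocyclisations of ynals and the intermolecular enantioselective Ni/chiral‑NHC alkyne–aldehyde reductive couplings; their combination in a stereocontrolled macrocyclisation has not been shown.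

Step 11
Reactants: 23 macrocyclic diol
Product: 24 [(1S,3R,4E,7Z,11R,12S,15R)-3-(acetyloxy)-11-hydroxy-4,8,12-trimethyl-14-oxo-13-oxabicyclo[10.3.2]heptadeca-4,7-dien-15-yl]methyl 2,2-dimethylpropanoate
Conditions: Ac2O (1.1 equiv), pyridine, DMAP (5 mol%), CH2Cl2, −20 → 0 °C
Reagents that add atoms: acetic anhydride, SMILES CC(=O)OC(C)=O
Why: Sterically controlled acylation: the allylic C3–OH is acetylated, whereas the C11–OH next to the fully substituted C12 is not.

Step 12
Reactants: 24 acetate pivalate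
Product: 25 (1S,3R,4E,7Z,11R,12S)-11-hydroxy-4,8,12-trimethyl-15-methylidene-14-oxo-13-oxabicyclo[10.3.2]heptadeca-4,7-dien-3-yl acetate
Conditions: DBU (2 equiv), CH2Cl2, 0 → 25 °C
Reagents that add atoms: none
Why: E1cB elimination of pivalate from the β‑acyloxy lactone unveils the α‑methylene lactone in the last step without affecting the acetate or the free C11–OH.

## Compound list

1 | 2-(2-bromoethyl)-1,3-dioxolane | BrCCC1OCCO1 | starting material
2 | propyne | CC#C | starting material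
3 | 1-bromobut-2-yne | CC#CCBr | starting material
4 | [2-(1,3-dioxolan-2-yl)ethyl]magnesium bromide | Br[Mg]CCC1OCCO1 | intermediate
5 | [2-(1,3-dioxolan-2-yl)ethyl]copper | [Cu]CCC1OCCO1 | intermediate
6 | [(1Z)-4-(1,3-dioxolan-2-yl)-2-methylbut-1-en-1-yl]copper | [Cu]/C=C(/C)CCC1OCCO1 | intermediate
7 | 2-[(3Z)-3-methyloct-3-en-6-yn-1-yl]-1,3-dioxolane | CC#CC/C=C(/C)CCC1OCCO1 | intermediate
8 | (4Z)-4-methylnon-4-en-7-ynal | CC#CC/C=C(/C)CCC=O | intermediate
9 | cyclohex-2-en-1-one | O=C1C=CCCC1 | starting material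
10 | 2-(bromomethyl)-1,3-dioxolane | BrCC1OCCO1 | starting material
11 | (1,3-dioxolan-2-ylmethyl)magnesium bromide | Br[Mg]CC1OCCO1 | intermediate
12 | bromomagnesium (3S)-3-(1,3-dioxolan-2-ylmethyl)cyclohex-1-en-1-olate | Br[Mg]OC1=C[C@H](CC2OCCO2)CCC1 | intermediate
13 | bromomagnesium alkoxide of (2R,3S)-3-(1,3-dioxolan-2-ylmethyl)-2-(hydroxymethyl)cyclohexan-1-one | Br[Mg]OC[C@@H]1C(=O)CCC[C@H]1CC2OCCO2 | intermediate
14 | (2R,3S)-3-(1,3-dioxolan-2-ylmethyl)-2-[(pivaloyloxy)methyl]cyclohexan-1-one (2,3-trans) | CC(C)(C)C(=O)OC[C@@H]1C(=O)CCC[C@H]1CC2OCCO2 | intermediate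
15 | lithium (5S,6R)-5-(1,3-dioxolan-2-ylmethyl)-6-[(pivaloyloxy)methyl]cyclohex-1-en-1-olate | CC(C)(C)C(=O)OC[C@@H]1C(O[Li])=CCC[C@H]1CC2OCCO2 | intermediate
16 | (2R,3S)-3-(1,3-dioxolan-2-ylmethyl)-6-[(4Z)-1-hydroxy-4-methylnon-4-en-7-yn-1-yl]-2-[(pivaloyloxy)methyl]cyclohexan-1-one, epimer mixture at C6 and C1′ | CC(C)(C)C(=O)OC[C@@H]1C(=O)C(C(O)CC/C(C)=C\CC#CC)CC[C@H]1CC2OCCO2 | intermediate
17 | (2R,3S)-3-(1,3-dioxolan-2-ylmethyl)-6-[(4Z)-4-methylnon-4-en-7-ynoyl]-2-[(pivaloyloxy)methyl]cyclohexan-1-one, keto/enol mixture | CC(C)(C)C(=O)OC[C@@H]1C(=O)C(C(=O)CC/C(C)=C\CC#CC)CC[C@H]1CC2OCCO2 | intermediate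
18 | (2S,5S,6R)-5-(1,3-dioxolan-2-ylmethyl)-2-methyl-2-[(4Z)-4-methylnon-4-en-7-ynoyl]-6-[(pivaloyloxy)methyl]cyclohexan-1-one | CC(C)(C)C(=O)OC[C@@H]1C(=O)[C@@](C(=O)CC/C(C)=C\CC#CC)(C)CC[C@H]1CC2OCCO2 | intermediate
19 | (2S,5S,6R)-5-(1,3-dioxolan-2-ylmethyl)-2-[(1R,4Z)-1-hydroxy-4-methylnon-4-en-7-yn-1-yl]-2-methyl-6-[(pivaloyloxy)methyl]cyclohexan-1-one | CC(C)(C)C(=O)OC[C@@H]1C(=O)[C@@]([C@H](O)CC/C(C)=C\CC#CC)(C)CC[C@H]1CC2OCCO2 | intermediate
20 | [(3R,4S,7S)-4-(1,3-dioxolan-2-ylmethyl)-7-[(1R,4Z)-1-hydroxy-4-methylnon-4-en-7-yn-1-yl]-7-methyl-2-oxooxepan-3-yl]methyl 2,2-dimethylpropanoate | CC(C)(C)C(=O)OC[C@@H]1C(=O)O[C@@]([C@H](O)CC/C(C)=C\CC#CC)(C)CC[C@H]1CC2OCCO2 | intermediate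
21 | [(3R,4S,7S)-7-[(1R,4Z)-1-hydroxy-4-methylnon-4-en-7-yn-1-yl]-7-methyl-2-oxo-4-(2-oxoethyl)oxepan-3-yl]methyl 2,2-dimethylpropanoate | CC(C)(C)C(=O)OC[C@@H]1C(=O)O[C@@]([C@H](O)CC/C(C)=C\CC#CC)(C)CC[C@H]1CC=O | intermediate
22 | O3-triethylsilyl ether of 23 | CC(C)(C)C(=O)OC[C@@H]1C(=O)O[C@@]2(C)CC[C@H]1C[C@@H](O[Si](CC)(CC)CC)/C(C)=C/C/C=C(/C)CC[C@H]2O | intermediate
23 | [(1S,3R,4E,7Z,11R,12S,15R)-3,11-dihydroxy-4,8,12-trimethyl-14-oxo-13-oxabicyclo[10.3.2]heptadeca-4,7-dien-15-yl]methyl 2,2-dimethylpropanoate | CC(C)(C)C(=O)OC[C@@H]1C(=O)O[C@@]2(C)CC[C@H]1C[C@@H](O)/C(C)=C/C/C=C(/C)CC[C@H]2O | intermediate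
24 | [(1S,3R,4E,7Z,11R,12S,15R)-3-(acetyloxy)-11-hydroxy-4,8,12-trimethyl-14-oxo-13-oxabicyclo[10.3.2]heptadeca-4,7-dien-15-yl]methyl 2,2-dimethylpropanoate | CC(C)(C)C(=O)OC[C@@H]1C(=O)O[C@@]2(C)CC[C@H]1C[C@@H](OC(C)=O)/C(C)=C/C/C=C(/C)CC[C@H]2O | intermediate
25 | (1S,3R,4E,7Z,11R,12S)-11-hydroxy-4,8,12-trimethyl-15-methylidene-14-oxo-13-oxabicyclo[10.3.2]heptadeca-4,7-dien-3-yl acetate (CNP0344673.1) | C=C1C(=O)O[C@@]2(C)CC[C@H]1C[C@@H](OC(C)=O)/C(C)=C/C/C=C(/C)CC[C@H]2O | target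

## Step count and risks

Total steps: 12. Longest linear sequence: 11 steps (1 → 7 → 8 → 16 → 17 → 18 → 19 → 20 → 21 → 23 → 24 → 25); the ring branch from 9 is 10 steps.

**Step 10 (the proposed new macrocyclisation).** Exo closure, oligomerisation or poor stereoinduction at C3 are possible. The fallback uses known chemistry, sets out from 20 and comes back at 23. Hydrozirconation of the methyl alkyne with Cp2Zr(H)Cl (Zr at the methyl‑bearing carbon) and iodination gives the vinyl iodide [(3R,4S,7S)-4-(1,3-dioxolan-2-ylmethyl)-7-[(1R,4Z,7E)-1-hydroxy-8-iodo-4-methylnona-4,7-dien-1-yl]-7-methyl-2-oxooxepan-3-yl]methyl 2,2-dimethylpropanoate F5. Acetal hydrolysis (TsOH, THF/H2O) gives the iodo aldehyde [(3R,4S,7S)-7-[(1R,4Z,7E)-1-hydroxy-8-iodo-4-methylnona-4,7-dien-1-yl]-7-methyl-2-oxo-4-(2-oxoethyl)oxepan-3-yl]methyl 2,2-dimethylpropanoate F6. An asymmetric Ni/Cr (Nozaki–Hiyama–Kishi) macrocyclisation with a chiral sulfonamide ligand at high dilution then closes C3–C4 with retention of the E geometry and gives 23.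

**Step 8 (Baeyer–Villiger on a hindered β‑hydroxy ketone beside a trisubstituted alkene).** The ketone may react slowly, and the Lewis acid may cause retro‑aldol cleavage or open the acetal. The fallback sets out from 19 and comes back at 20. Excess mCPBA (NaHCO3, CH2Cl2) is allowed to do both the ring expansion and the epoxidation of C7=C8, giving the epoxy lactone [(3R,4S,7S)-4-(1,3-dioxolan-2-ylmethyl)-7-{(1R)-3-[cis-3-(but-2-yn-1-yl)-2-methyloxiran-2-yl]-1-hydroxypropyl}-7-methyl-2-oxooxepan-3-yl]methyl 2,2-dimethylpropanoate F4 (both epoxide faces). Stereospecific, retentive deoxygenation (cat. Re2O7, P(OPh)3, toluene, 100 °C) restores the Z alkene and gives 20.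

**Step 1 (alkylation of the alkenylcopper with a propargylic bromide).** SN2′ attack would give an allene instead of the skipped enyne. The fallback sets out from the alkenylcopper 6 and comes back at 7. Iodinolysis of 6 gives the vinyl iodide 2-[(3Z)-4-iodo-3-methylbut-3-en-1-yl]-1,3-dioxolane F1. Iodine–lithium exchange (t‑BuLi, Et2O, −78 °C) and paraformaldehyde give the allylic alcohol (2Z)-5-(1,3-dioxolan-2-yl)-3-methylpent-2-en-1-ol F2. CBr4/PPh3 gives the allylic bromide 2-[(3Z)-5-bromo-3-methylpent-3-en-1-yl]-1,3-dioxolane F3. CuBr‑catalysed coupling with prop‑1‑ynylmagnesium bromide (SN2 at the primary allylic bromide, geometry retained) gives 7.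

Further compounds
F1 | step 1 | 2-[(3Z)-4-iodo-3-methylbut-3-en-1-yl]-1,3-dioxolane | I/C=C(/C)CCC1OCCO1
F2 | step 1 | (2Z)-5-(1,3-dioxolan-2-yl)-3-methylpent-2-en-1-ol | OC/C=C(/C)CCC1OCCO1
F3 | step 1 | 2-[(3Z)-5-bromo-3-methylpent-3-en-1-yl]-1,3-dioxolane | BrC/C=C(/C)CCC1OCCO1
F4 | step 8 | [(3R,4S,7S)-4-(1,3-dioxolan-2-ylmethyl)-7-{(1R)-3-[cis-3-(but-2-yn-1-yl)-2-methyloxiran-2-yl]-1-hydroxypropyl}-7-methyl-2-oxooxepan-3-yl]methyl 2,2-dimethylpropanoate | CC(C)(C)C(=O)OC[C@@H]1C(=O)O[C@@]([C@H](O)CCC2(C)OC2CC#CC)(C)CC[C@H]1CC1OCCO1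
F5 | step 10 | [(3R,4S,7S)-4-(1,3-dioxolan-2-ylmethyl)-7-[(1R,4Z,7E)-1-hydroxy-8-iodo-4-methylnona-4,7-dien-1-yl]-7-methyl-2-oxooxepan-3-yl]methyl 2,2-dimethylpropanoate | CC(C)(C)C(=O)OC[C@@H]1C(=O)O[C@@]([C@H](O)CC/C(C)=C\C/C=C(\C)I)(C)CC[C@H]1CC1OCCO1
F6 | step 10 | [(3R,4S,7S)-7-[(1R,4Z,7E)-1-hydroxy-8-iodo-4-methylnona-4,7-dien-1-yl]-7-methyl-2-oxo-4-(2-oxoethyl)oxepan-3-yl]methyl 2,2-dimethylpropanoate | CC(C)(C)C(=O)OC[C@@H]1C(=O)O[C@@]([C@H](O)CC/C(C)=C\C/C=C(\C)I)(C)CC[C@H]1CC=O
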